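Count in equivalents, n, the incoming ligands charged per starting complex: 1.20 in dusk, 1.50 in midnight, 4.00 in winter.

| flask | starting complex | incoming ligand | leaving ligand | remark | time |
|---|---|---|---|---|---|
| larch | 0.010 M | 0.0074 M | 10 mM | run made earlier |  |
| elm | 0.010 M | 0.034 M | 10 mM | run made earlier |  |
| dusk | 0.010 M | 0.0120 M | 10.0 mM |  | 2.0 h |
| midnight | 0.010 M | 0.0150 M | 10.0 mM |  | 2.0 h |
| winter | 0.010 M | 0.0400 M | 10.0 mM |  | 2.0 h |

| run | time / min | complex with one exchanged / % | complex with three exchanged / % |
|---|---|---|---|
| larch | 5.00 | 20.7 | 0.6 |
| larch | 12.0 | 32.7 | 1.0 |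
| larch | 25.0 | 39.0 | 1.6 |
| larch | 60.0 | 40.5 | 1.1 |
| elm | 8.00 | 44.7 | 2.0 |
| elm | 20.0 | 32.3 | 1.2 |
| elm | 40.0 | 23.4 | 1.2 |
| elm | 60.0 | 19.2 | 1.0 |

(each reading ± 0.3 percentage points)



- how much complex with one exchanged is there at the end, in percent of the starting complex charged: for each flask in turn (dusk, midnight, winter)

My reckoning assumes 4 sites per complex and starts from two extreme versions of dusk. If each ligand stopped at the first exchange, dusk would hold 100% one-exchanged. If each complex touched ran straight through to four exchanged, dusk would hold none, and 30.0% four-exchanged. Larch, with 0.740 equivalents, reads 40.5% one-exchanged at 60.0 min, below the 74.0% that stopping at the first exchange allows there, and three-exchanged reads 1.1%, so I assume intermediates hold little. I also assume that the unreacted pool, fraction m, is used per molecule twice as fast as one-exchanged. Then one-exchanged is a = 4P(√m − m), where P is the ceiling of one-exchanged, reached where m has fallen to a quarter. The ligand balance gives √m = (3 − √(1 + 2n))/2. Taking its last reading as its end, larch gives P = 49.4%. Elm then tests it: 18.4% reckoned for the ligand used up, 19.2% read at 60.0 min, after 23.4% at 40.0 min, so the elm readings are still falling towards it.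

With ligand as limiting reagent, dusk should end at 48.2% and midnight at 49.4%. Winter's budget reckons an end value of zero, so what I expect there is an unfinished tail. Late in a run each one-exchanged still needs 3 ligands, so I take a to fall as r·a·(a − e), with e the budget's end value, 18.4% in elm and zero in winter, and the elm readings between 20.0 min and 40.0 min give r = 10.1 h⁻¹. Hence I expect winter to hold about 4.95% at 2.0 h.

The forecast differs: 33%, 30% and 14%, starting from “The first exchange is fast and reversible”.

The flasks give 46.5%, 46.5% and 5.10%.

    starting complex + incoming ligand → leaving ligand + complex with one exchanged (k = 0.235 M⁻¹ s⁻¹)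
    complex with one exchanged + incoming ligand → leaving ligand + complex with two exchanged (k = 0.0804 M⁻¹ s⁻¹)
    complex with two exchanged + incoming ligand → leaving ligand + complex with three exchanged (k = 0.577 M⁻¹ s⁻¹)
    complex with three exchanged + incoming ligand → leaving ligand + complex with four exchanged (k = 1.81 M⁻¹ s⁻¹)
    starting complex ⇌ dormant form (K = 0.720, k = 0.0451 s⁻¹)
    starting complex → decomposition product (k = 2.51 × 10⁻⁶ s⁻¹)

In midnight, starting complex enters the dormant form with a forward half-life of 0.26 min, shorter than the 3.28 min of its exchange at the charged ligand, and one-exchanged reacts at 0.588 of the rate constant of the pool of these two. Applied to the pools that stand at the end, 31.3% in dusk and 23.7% in midnight, P gives 48.7% and 49.4%, while the ceiling reckoned from that ratio is 46.9%.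

The data were computed from invented constants; noise was put on by code.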